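**Retrosynthetic overview**
- Side chain last: target ⇐ Wittig methylenation of an α-hydroxymethyl aldehyde ⇐ amine-catalysed α-hydroxymethylation (sets the side-chain stereocenter) ⇐ linear hydroformylation of an allyl group; the angelate goes on the secondary ring hydroxyl before that.
- cis-1,3-Diol ⇐ LiAlH4 on an α,β-epoxy ketone ⇐ nucleophilic epoxidation of a β-methyl enone ⇐ MeLi addition and oxidative 1,3-transposition of the isomeric enone.
- Allyl-substituted enone ⇐ ketone dehydrogenation ⇐ Tsuji decarboxylative allylation of a bicyclic allyl β-keto ester.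
- Bicyclic β-keto ester ⇐ one cationic cascade that closes ring A and then ring B of an acyclic (Z)-dienyl β-keto ester under a confined chiral Brønsted acid (Z-olefin gives the cis ring fusion; first stereocenters).
- Acyclic precursor ⇐ nerol + allyl acetoacetate; angelic acid is the third building block.

Assumption: the SMILES is taken as written, that is a cis-fused decalin (ring-fusion H and CH3 on the same face; labdane descriptors 5R,6S,8R,9R,10S,13R) carrying a (Z)-2-methylbut-2-enoate (angelate).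

**Step 1**
Reactants: 1 nerol; 2 allyl acetoacetate
Product: 4 prop-2-en-1-yl (6Z)-7,11-dimethyl-3-oxododeca-6,10-dienoate, via neryl bromide 3 (not isolated)
Conditions: 1, PBr3 (0.4 equiv), Et2O, −10 °C, crude 3; 2, NaH then n-BuLi, THF, 0 °C; add 3, 0 °C; 1 M HCl
Reagents that add atoms: none
Why: PBr3 bromination of the primary allylic alcohol keeps the Z-olefin, and Huckin–Weiler γ-alkylation of the acetoacetate dianion (SN2 at the allylic bromide) joins the two pieces without forming a stereocenter.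

**Step 2**
Reactants: 4 prop-2-en-1-yl (6Z)-7,11-dimethyl-3-oxododeca-6,10-dienoate
Product: 5 prop-2-en-1-yl (1R,4aR,8aS)-5,5,8a-trimethyl-2-oxodecahydronaphthalene-1-carboxylate (cis-fused: 4a-H and 8a-CH3 on the same face)
Conditions: confined BINOL-derived imidodiphosphorimidate Brønsted acid (IDPi, 5 mol %, the enantiomer that gives 4aR,8aS), (CF3)3COH/CHCl3, −40 °C
Reagents that add atoms: none
Why: Proposed new method: the confined chiral acid protonates the terminal trisubstituted olefin inside its anion pocket, the tertiary cation is captured by the (6Z)-olefin and then by the enol carbon of the β-keto ester in an anti addition that turns the Z geometry into the cis ring fusion while the chiral counter-anion selects the olefin face and so sets C4a and C8a (C1 equilibrates as a β-keto ester), O-capture being reversible under the acid whereas C–C bond formation is not; the closest known reactions are the imidodiphosphorimidate-catalysed enantioselective polyene cyclisation of (E,E)-homofarnesol with an alcohol terminus and the racemic SnCl4-promoted cyclisation of β-keto ester polyenes, but an enol-carbon terminus and a Z-olefin have not been shown in the catalytic asymmetric version.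

**Step 3**
Reactants: 5 prop-2-en-1-yl (1R,4aR,8aS)-5,5,8a-trimethyl-2-oxodecahydronaphthalene-1-carboxylate
Product: 6 (1R,4aR,8aS)-5,5,8a-trimethyl-1-(prop-2-en-1-yl)octahydronaphthalen-2(1H)-one
Conditions: Pd(PPh3)4 (5 mol %), THF, 25 °C
Reagents that add atoms: none
Why: Tsuji decarboxylative allylation, in which zerovalent palladium ionises the allyl ester, CO2 is lost to give the regiodefined C1 enolate, and the π-allyl unit is expected to return to C1 on the face syn to the 8a-methyl and away from the folded gem-dimethyl ring, setting 1R at a centre that stays epimerisable.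

**Step 4**
Reactants: 6 (1R,4aR,8aS)-5,5,8a-trimethyl-1-(prop-2-en-1-yl)octahydronaphthalen-2(1H)-one
Product: 7 (1R,4aR,8aS)-5,5,8a-trimethyl-1-(prop-2-en-1-yl)-4a,5,6,7,8,8a-hexahydronaphthalen-2(1H)-one
Conditions: LiN(iPr)2, THF, −78 °C; then N-tert-butylbenzenesulfinimidoyl chloride, −78 °C
Reagents that add atoms: none
Why: Mukaiyama dehydrogenation, in which kinetic deprotonation takes the unhindered C3 methylene rather than the C1 methine beside the quaternary carbon, and sulfur capture with syn-elimination gives the C3=C4 enone without touching a stereocenter.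

**Step 5**
Reactants: 7 (1R,4aR,8aS)-5,5,8a-trimethyl-1-(prop-2-en-1-yl)-4a,5,6,7,8,8a-hexahydronaphthalen-2(1H)-one
Product: 9 (4S,4aR,8aR)-3,4a,8,8-tetramethyl-4-(prop-2-en-1-yl)-4a,5,6,7,8,8a-hexahydronaphthalen-1(4H)-one, via tertiary allylic alcohol 8 (not isolated)
Conditions: MeLi, CeCl3, THF, −78 °C; H2O; crude 8, pyridinium chlorochromate [C5H5NH][CrO3Cl], 4 Å MS, CH2Cl2, 25 °C
Reagents that add atoms: methyllithium, C[Li]; pyridinium chlorochromate, [O-][Cr](=O)(=O)Cl.c1cc[nH+]cc1 (supplies the new carbonyl oxygen)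
Why: 1,2-addition of the methyl nucleophile to the enone followed by Dauben–Babler oxidative transposition ([3,3] shift of the chromate ester, then oxidation) moves the carbonyl to the other end of the allyl system and leaves the methyl on the new trisubstituted olefin, the carbinol centre of 8 being erased so that its configuration does not matter.

**Step 6**
Reactants: 9 (4S,4aR,8aR)-3,4a,8,8-tetramethyl-4-(prop-2-en-1-yl)-4a,5,6,7,8,8a-hexahydronaphthalen-1(4H)-one
Product: 10 (2S,3S,4R,4aR,8aR)-2,3-epoxy-3,4a,8,8-tetramethyl-4-(prop-2-en-1-yl)octahydronaphthalen-1(2H)-one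
Conditions: 30% H2O2, NaOH (0.3 equiv), MeOH, 0 °C
Reagents that add atoms: hydrogen peroxide, OO
Why: Weitz–Scheffer nucleophilic epoxidation, the reaction used to make isophorone oxide, in which hydroperoxide is expected to add to the β-carbon trans to the adjacent allyl group and opposite the angular methyl, setting C2 and C3 with the oxygen that becomes the tertiary hydroxyl.

**Step 7**
Reactants: 10 (2S,3S,4R,4aR,8aR)-2,3-epoxy-3,4a,8,8-tetramethyl-4-(prop-2-en-1-yl)octahydronaphthalen-1(2H)-one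
Product: 11 (1S,3R,4R,4aS,8aR)-3,4a,8,8-tetramethyl-4-(prop-2-en-1-yl)decahydronaphthalene-1,3-diol
Conditions: LiAlH4, THF, 0 → 65 °C; then H2O
Reagents that add atoms: none
Why: LiAlH4 reduction, in which hydride should attack the ketone anti to the epoxide oxygen and to the gem-dimethyl carbon that flanks the same face (giving the 1S carbinol cis to the epoxide) and then opens the epoxide by SN2 at its secondary carbon, the tertiary carbon being blocked, so that the tertiary 3R hydroxyl keeps the epoxide configuration and a cis-1,3-diol results.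

**Step 8**
Reactants: 11 (1S,3R,4R,4aS,8aR)-3,4a,8,8-tetramethyl-4-(prop-2-en-1-yl)decahydronaphthalene-1,3-diol; 12 angelic acid
Product: 13 (1S,3R,4R,4aS,8aR)-3-hydroxy-3,4a,8,8-tetramethyl-4-(prop-2-en-1-yl)decahydronaphthalen-1-yl (2Z)-2-methylbut-2-enoate
Conditions: 12, 2,4,6-trichlorobenzoyl chloride, Et3N, toluene, 25 °C; then 11, 80 °C
Reagents that add atoms: none
Why: Yamaguchi-type mixed-anhydride esterification run without DMAP to avoid Z-to-E isomerisation to the tiglate, in which only the secondary hydroxyl is acylated and the tertiary one is inert.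

**Step 9**
Reactants: 13 (1S,3R,4R,4aS,8aR)-3-hydroxy-3,4a,8,8-tetramethyl-4-(prop-2-en-1-yl)decahydronaphthalen-1-yl (2Z)-2-methylbut-2-enoate
Product: 14 (1S,3R,4R,4aS,8aR)-3-hydroxy-3,4a,8,8-tetramethyl-4-(4-oxobutyl)decahydronaphthalen-1-yl (2Z)-2-methylbut-2-enoate
Conditions: Rh(acac)(CO)2 (1 mol %), Xantphos (2 mol %), CO/H2 (1:1, 10 bar), toluene, 70 °C
Reagents that add atoms: carbon monoxide, [C-]#[O+]
Why: Linear-selective rhodium-catalysed hydroformylation with a wide-bite-angle bisphosphine converts only the monosubstituted olefin, the trisubstituted conjugated angelate olefin being inert.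

**Step 10**
Reactants: 14 (1S,3R,4R,4aS,8aR)-3-hydroxy-3,4a,8,8-tetramethyl-4-(4-oxobutyl)decahydronaphthalen-1-yl (2Z)-2-methylbut-2-enoate
Product: 15 (1S,3R,4R,4aS,8aR)-3-hydroxy-4-[(3S)-3-(hydroxymethyl)-4-oxobutyl]-3,4a,8,8-tetramethyldecahydronaphthalen-1-yl (2Z)-2-methylbut-2-enoate
Conditions: (R)-2-[diphenyl(trimethylsilyloxy)methyl]pyrrolidine (20 mol %), 37% aq. CH2O, pH 7 phosphate buffer, toluene, 25 °C
Reagents that add atoms: formaldehyde, C=O
Why: Enamine organocatalysis (diarylprolinol silyl ether-catalysed α-hydroxymethylation), in which the catalyst shields one enamine face so that formaldehyde adds to give the S aldehyde under catalyst control, independent of the remote ring stereocenters; the R catalyst is assigned from the usual steric-shielding model and the other enantiomer is used if the sense proves opposite.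

**Step 11**
Reactants: 15 (1S,3R,4R,4aS,8aR)-3-hydroxy-4-[(3S)-3-(hydroxymethyl)-4-oxobutyl]-3,4a,8,8-tetramethyldecahydronaphthalen-1-yl (2Z)-2-methylbut-2-enoate
Product: 16 (1S,3R,4R,4aS,8aR)-3-hydroxy-4-[(3R)-3-(hydroxymethyl)pent-4-en-1-yl]-3,4a,8,8-tetramethyldecahydronaphthalen-1-yl (2Z)-2-methylbut-2-enoate
Conditions: Ph3PCH3Br, KN(SiMe3)2 (4 equiv of ylide), THF, −78 → 0 °C
Reagents that add atoms: methyltriphenylphosphonium bromide, C[P+](c1ccccc1)(c1ccccc1)c1ccccc1.[Br-]
Why: Wittig methylenation at low temperature, with excess ylide to cover the two free hydroxyls, turns the formyl group into the vinyl group without attacking the hindered unsaturated ester, and the side-chain descriptor changes from S to R by priority only.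

**Compound list**
1 | nerol, (2Z)-3,7-dimethylocta-2,6-dien-1-ol | CC(C)=CCC/C(C)=C\CO | starting material
2 | allyl acetoacetate, prop-2-en-1-yl 3-oxobutanoate | CC(=O)CC(=O)OCC=C | starting material
3 | neryl bromide, (2Z)-1-bromo-3,7-dimethylocta-2,6-diene | CC(C)=CCC/C(C)=C\CBr | intermediate
4 | prop-2-en-1-yl (6Z)-7,11-dimethyl-3-oxododeca-6,10-dienoate | C=CCOC(=O)CC(=O)CC/C=C(/C)CCC=C(C)C | intermediate
5 | prop-2-en-1-yl (1R,4aR,8aS)-5,5,8a-trimethyl-2-oxodecahydronaphthalene-1-carboxylate | C=CCOC(=O)[C@@H]1[C@@]2(C)CCCC(C)(C)[C@H]2CCC1=O | intermediate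
6 | (1R,4aR,8aS)-5,5,8a-trimethyl-1-(prop-2-en-1-yl)octahydronaphthalen-2(1H)-one | C=CC[C@@H]1[C@@]2(C)CCCC(C)(C)[C@H]2CCC1=O | intermediate
7 | (1R,4aR,8aS)-5,5,8a-trimethyl-1-(prop-2-en-1-yl)-4a,5,6,7,8,8a-hexahydronaphthalen-2(1H)-one | C=CC[C@@H]1[C@@]2(C)CCCC(C)(C)[C@H]2C=CC1=O | intermediate
8 | (1R,4aR,8aS)-2,5,5,8a-tetramethyl-1-(prop-2-en-1-yl)-1,2,4a,5,6,7,8,8a-octahydronaphthalen-2-ol (both C2 epimers) | C=CC[C@@H]1[C@@]2(C)CCCC(C)(C)[C@H]2C=CC1(C)O | intermediate
9 | (4S,4aR,8aR)-3,4a,8,8-tetramethyl-4-(prop-2-en-1-yl)-4a,5,6,7,8,8a-hexahydronaphthalen-1(4H)-one | C=CC[C@@H]1[C@@]2(C)CCCC(C)(C)[C@H]2C(=O)C=C1C | intermediate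
10 | (2S,3S,4R,4aR,8aR)-2,3-epoxy-3,4a,8,8-tetramethyl-4-(prop-2-en-1-yl)octahydronaphthalen-1(2H)-one | C=CC[C@@H]1[C@@]2(C)CCCC(C)(C)[C@H]2C(=O)[C@H]3O[C@]31C | intermediate
11 | (1S,3R,4R,4aS,8aR)-3,4a,8,8-tetramethyl-4-(prop-2-en-1-yl)decahydronaphthalene-1,3-diol | C=CC[C@@H]1[C@@]2(C)CCCC(C)(C)[C@H]2[C@@H](O)C[C@@]1(C)O | intermediate
12 | angelic acid, (2Z)-2-methylbut-2-enoic acid | C/C=C(/C)C(=O)O | starting material
13 | (1S,3R,4R,4aS,8aR)-3-hydroxy-3,4a,8,8-tetramethyl-4-(prop-2-en-1-yl)decahydronaphthalen-1-yl (2Z)-2-methylbut-2-enoate | C=CC[C@@H]1[C@@]2(C)CCCC(C)(C)[C@H]2[C@@H](OC(=O)/C(C)=C\C)C[C@@]1(C)O | intermediate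
14 | (1S,3R,4R,4aS,8aR)-3-hydroxy-3,4a,8,8-tetramethyl-4-(4-oxobutyl)decahydronaphthalen-1-yl (2Z)-2-methylbut-2-enoate | O=CCCC[C@@H]1[C@@]2(C)CCCC(C)(C)[C@H]2[C@@H](OC(=O)/C(C)=C\C)C[C@@]1(C)O | intermediate
15 | (1S,3R,4R,4aS,8aR)-3-hydroxy-4-[(3S)-3-(hydroxymethyl)-4-oxobutyl]-3,4a,8,8-tetramethyldecahydronaphthalen-1-yl (2Z)-2-methylbut-2-enoate | O=C[C@H](CO)CC[C@@H]1[C@@]2(C)CCCC(C)(C)[C@H]2[C@@H](OC(=O)/C(C)=C\C)C[C@@]1(C)O | intermediate
16 | (1S,3R,4R,4aS,8aR)-3-hydroxy-4-[(3R)-3-(hydroxymethyl)pent-4-en-1-yl]-3,4a,8,8-tetramethyldecahydronaphthalen-1-yl (2Z)-2-methylbut-2-enoate | C=C[C@H](CO)CC[C@@H]1[C@@]2(C)CCCC(C)(C)[C@H]2[C@@H](OC(=O)/C(C)=C\C)C[C@@]1(C)O | target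

**Step count and risks**
Total step count: 11. Longest linear sequence: 11 (the route is fully linear).

Steps most likely to fail:

Step 2 (the new cyclisation: enantioselectivity, and C- versus O-termination, are untested). The fallback uses known chemistry, sets out from 4 and comes back at 5. Shi epoxidation of the terminal olefin of 4 (L-fructose-derived Shi ketone, KHSO5, buffered MeCN/dimethoxymethane, 0 °C, stopped at partial conversion) gives prop-2-en-1-yl (6Z)-9-[(2S)-3,3-dimethyloxiran-2-yl]-7-methyl-3-oxonon-6-enoate F1. MeAlCl2 in CH2Cl2 at −78 °C then triggers the epoxide-initiated bicyclisation, in which the epoxide carbon fixes the chair of ring A and the Z-olefin again gives the cis fusion, to prop-2-en-1-yl (1R,4aS,6S,8aS)-6-hydroxy-5,5,8a-trimethyl-2-oxodecahydronaphthalene-1-carboxylate F2. The extra hydroxyl is removed by Barton–McCombie deoxygenation: 1,1'-thiocarbonyldiimidazole gives prop-2-en-1-yl (1R,4aS,6S,8aS)-6-[(1H-imidazol-1-ylcarbonothioyl)oxy]-5,5,8a-trimethyl-2-oxodecahydronaphthalene-1-carboxylate F3, and Bu3SnH with AIBN in toluene at 110 °C returns 5.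

Step 3 (the facial sense of the allyl transfer at C1 is predicted, not known, and a wrong epimer would be carried through). The fallback sets out from 5 and comes back at 6. K2CO3 and allyl bromide in acetone alkylate 5 to prop-2-en-1-yl (1R,4aR,8aS)-5,5,8a-trimethyl-2-oxo-1-(prop-2-en-1-yl)decahydronaphthalene-1-carboxylate F4, whose C1 configuration is immaterial. Pd(OAc)2 and PPh3 with HCO2H and Et3N in THF then effect decarboxylative protonation to 6. Because the C1–H bond is now formed last, the same facial bias of the enolate gives the C1 epimer opposite to the one from step 3.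

Step 6 (very hindered β,β-disubstituted enone; face selectivity and base-induced epimerisation are the concerns). The fallback sets out from 9 and comes back at 11. Conjugate borylation catalysed by monovalent copper (CuCl, NaOtBu, DPEphos, bis(pinacolato)diboron, MeOH, THF) gives (3S,4S,4aR,8aR)-3,4a,8,8-tetramethyl-4-(prop-2-en-1-yl)-3-(4,4,5,5-tetramethyl-1,3,2-dioxaborolan-2-yl)octahydronaphthalen-1(2H)-one F5. Oxidation with NaBO3·4H2O, with retention, gives (3R,4R,4aR,8aR)-3-hydroxy-3,4a,8,8-tetramethyl-4-(prop-2-en-1-yl)octahydronaphthalen-1(2H)-one F6. Narasaka–Prasad reduction (Et2BOMe, NaBH4, THF/MeOH, −78 °C) then gives the syn-1,3-diol 11.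

**Further compounds**
F1 | step 2 | prop-2-en-1-yl (6Z)-9-[(2S)-3,3-dimethyloxiran-2-yl]-7-methyl-3-oxonon-6-enoate | C=CCOC(=O)CC(=O)CC/C=C(/C)CC[C@@H]1OC1(C)C
F2 | step 2 | prop-2-en-1-yl (1R,4aS,6S,8aS)-6-hydroxy-5,5,8a-trimethyl-2-oxodecahydronaphthalene-1-carboxylate | C=CCOC(=O)[C@@H]1[C@@]2(C)CC[C@H](O)C(C)(C)[C@H]2CCC1=O
F3 | step 2 | prop-2-en-1-yl (1R,4aS,6S,8aS)-6-[(1H-imidazol-1-ylcarbonothioyl)oxy]-5,5,8a-trimethyl-2-oxodecahydronaphthalene-1-carboxylate | C=CCOC(=O)[C@@H]1[C@@]2(C)CC[C@H](OC(=S)n3ccnc3)C(C)(C)[C@H]2CCC1=O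
F4 | step 3 | prop-2-en-1-yl (1R,4aR,8aS)-5,5,8a-trimethyl-2-oxo-1-(prop-2-en-1-yl)decahydronaphthalene-1-carboxylate | C=CCOC(=O)[C@]1(CC=C)[C@@]2(C)CCCC(C)(C)[C@H]2CCC1=O
F5 | step 6 | (3S,4S,4aR,8aR)-3,4a,8,8-tetramethyl-4-(prop-2-en-1-yl)-3-(4,4,5,5-tetramethyl-1,3,2-dioxaborolan-2-yl)octahydronaphthalen-1(2H)-one | C=CC[C@@H]1[C@@]2(C)CCCC(C)(C)[C@H]2C(=O)C[C@@]1(C)B1OC(C)(C)C(C)(C)O1
F6 | step 6 | (3R,4R,4aR,8aR)-3-hydroxy-3,4a,8,8-tetramethyl-4-(prop-2-en-1-yl)octahydronaphthalen-1(2H)-one | C=CC[C@@H]1[C@@]2(C)CCCC(C)(C)[C@H]2C(=O)C[C@@]1(C)O
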